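The target is a diaryl ether in which ring B bears only the ether oxygen on C1' and a bromine on the adjacent C2'. This vicinal O/Br pair is read as the two ends of a benzyne triple bond, so the route rests on disconnecting O–C1' and C2'–Br together. In one operation the key step unites a perbrominated phenoxide (ring A), benzyne and a positive-bromine donor, with no metal that could disturb the four ring A bromines. The precursor is tetrabromoguaiacol, a fully substituted phenol whose second oxygen is masked as a methyl ether, used as its dry potassium salt; demethylation then reveals the target.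

Key step: step 2

Remark: the target has no stereocentre and no configurationally stable axis (ring B has a single ortho substituent), so it is one achiral compound and no stereocontrol is needed.

Step 1
Reactants: 1 guaiacol (2-methoxyphenol); 2 bromine
Product: 3 3,4,5,6-tetrabromo-2-methoxyphenol (tetrabromoguaiacol)
Conditions: Br2 (6 equiv), Fe powder (cat.), AcOH, rt → 60 °C; aq NaHSO3
Reagents that add atoms: bromine (2), BrBr
Why: All four ring C–H positions of guaiacol lie ortho or para to either the hydroxyl (C4, C6) or the methoxy group (C3, C5), so exhaustive electrophilic aromatic bromination (SEAr, FeBr3 formed in situ for the last, deactivated position) should fill every one of them, and the bisulfite work-up returns any ipso-brominated dienone to the phenol.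

Step 2
Reactants: 3 3,4,5,6-tetrabromo-2-methoxyphenol; 4 2-(trimethylsilyl)phenyl trifluoromethanesulfonate; 5 carbon tetrabromide
Product: 9 1,2,3,4-tetrabromo-5-(2-bromophenoxy)-6-methoxybenzene, via potassium tetrabromoguaiacolate 6 (not isolated), via benzyne 7 (not isolated), via 2-aryloxyphenylpotassium 8 (not isolated)
Conditions: KH (1.0 equiv), THF, 0 °C → rt; then CBr4 (4 equiv), spray-dried KF (3 equiv), 18-crown-6 (3 equiv), 4 (1.5 equiv, syringe pump), THF, 0 °C → rt, dark
Reagents that add atoms: 2-(trimethylsilyl)phenyl trifluoromethanesulfonate (4), C[Si](C)(C)c1ccccc1OS(=O)(=O)C(F)(F)F; carbon tetrabromide (5), BrC(Br)(Br)Br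
Why: Proposed new method: fluoride attacks silicon of 4 and triflate leaves to release benzyne 7 slowly; the crown-separated phenoxide 6 adds through oxygen to give aryl anion 8, whose carbanion at C2' attacks a bromine of CBr4 (halophilic substitution, expelling tribromomethanide), so O–C1' and C2'–Br are made across the former triple bond. The closest known reaction type is the transition-metal-free three-component coupling of silylaryl triflate-derived arynes with a heteroatom nucleophile and a positive-halogen donor such as a polyhalomethane; what is untested is a doubly ortho-substituted, weakly nucleophilic perbromophenoxide as the nucleophile together with bromine capture. No ring is closed and no stereocentre is formed, and because benzyne is symmetric there is no regiochemical question. The selectivity required is capture of 8 by bromine in preference to a proton or a second benzyne; it is secured by the absence of any O–H or acidic C–H (salt preformed with KH, which leaves only H2; dry KF; THF), by a several-fold excess of CBr4 and by slow addition of 4 so that benzyne stays dilute. Ring A of 6 has no C–H that the bromine donor could attack, and the medium holds no metal able to insert into C–Br bonds. Should 8 take bromine from a ring A C–Br instead (most readily the one on the carbon flanking the ether oxygen, C6 of 3, through a six-membered transition state), the resulting ring A anion is rebrominated by CBr4 and the same product 9 results.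

Step 3
Reactants: 9 1,2,3,4-tetrabromo-5-(2-bromophenoxy)-6-methoxybenzene
Product: 11 2,3,4,5-tetrabromo-6-(2-bromophenoxy)phenol (target), via aryloxydibromoborane 10 (not isolated)
Conditions: BBr3 (3 equiv), CH2Cl2, −78 °C → rt; then H2O
Reagents that add atoms: none
Why: BBr3 ether cleavage: boron coordinates the methoxy oxygen and bromide displaces the methyl group by SN2 to give borate 10, hydrolysed on work-up, while the diaryl ether oxygen, a weaker donor flanked only by sp2 carbons that bromide cannot attack, and the five aryl C–Br bonds should stay untouched.

Compound list
1 | guaiacol (2-methoxyphenol) | COc1ccccc1O | starting material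
2 | bromine | BrBr | starting material
3 | 3,4,5,6-tetrabromo-2-methoxyphenol (tetrabromoguaiacol) | COc1c(O)c(Br)c(Br)c(Br)c1Br | intermediate
4 | 2-(trimethylsilyl)phenyl trifluoromethanesulfonate | C[Si](C)(C)c1ccccc1OS(=O)(=O)C(F)(F)F | starting material
5 | carbon tetrabromide | BrC(Br)(Br)Br | starting material
6 | potassium 3,4,5,6-tetrabromo-2-methoxyphenolate | [K+].[O-]c1c(OC)c(Br)c(Br)c(Br)c1Br | intermediate
7 | benzyne (1,2-didehydrobenzene) | C1#CC=CC=C1 | intermediate
8 | [2-(2,3,4,5-tetrabromo-6-methoxyphenoxy)phenyl]potassium | COc1c(Oc2ccccc2[K])c(Br)c(Br)c(Br)c1Br | intermediate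
9 | 1,2,3,4-tetrabromo-5-(2-bromophenoxy)-6-methoxybenzene | COc1c(Oc2ccccc2Br)c(Br)c(Br)c(Br)c1Br | intermediate
10 | dibromo[2,3,4,5-tetrabromo-6-(2-bromophenoxy)phenoxy]borane | BrB(Br)Oc1c(Br)c(Br)c(Br)c(Br)c1Oc1ccccc1Br | intermediate
11 | 2,3,4,5-tetrabromo-6-(2-bromophenoxy)phenol | Oc1c(Br)c(Br)c(Br)c(Br)c1Oc1ccccc1Br | target

Total step count: 3. Longest linear sequence: 3 steps (1 → 3 → 9 → 11).

Steps most likely to fail

Step 2 (proposed new method). The hindered, weakly nucleophilic phenoxide may lose the race for benzyne to fluoride, bromide or tribromomethanide. The aryl anion may be protonated before it meets the bromine donor. Dibromocarbene shed by tribromomethanide may also consume phenoxide. The fallback uses known chemistry, sets out from 3 and returns to the route at 9. Nucleophilic aromatic substitution of 3 on 1-fluoro-2-nitrobenzene (K2CO3, DMF, 100 °C) should give 1,2,3,4-tetrabromo-5-methoxy-6-(2-nitrophenoxy)benzene F1. Reduction of the nitro group with Fe/NH4Cl in EtOH/H2O, which leaves aryl bromides alone, should give 2-(2,3,4,5-tetrabromo-6-methoxyphenoxy)aniline F2. Diazotisation (NaNO2, 48% HBr/AcOH, 0 °C) gives 2-(2,3,4,5-tetrabromo-6-methoxyphenoxy)benzenediazonium bromide F3, and Sandmeyer bromination with CuBr/HBr at 60 °C delivers 9.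

Step 1. Bromination may stall before the fourth bromine enters the crowded position ortho to the methoxy group, or hot HBr may strip the O-methyl group. The fallback sets out from 1 and returns at 3, and it installs the methyl group last instead of carrying it through the bromination. Guaiacol is brominated with excess Br2 in AcOH and then heated with 48% HBr/AcOH at reflux so that ether cleavage is driven to completion. After a reductive (Na2S2O4) work-up this should give 3,4,5,6-tetrabromobenzene-1,2-diol (tetrabromocatechol) F4, which can also be purchased. Mono-O-methylation of the symmetrical diol with MeI (1.0 equiv) and Li2CO3 in DMF then gives 3. Unreacted diol and any dimethyl ether are removed by their different acidity.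

Step 3. Cleavage may stay incomplete because the methoxy oxygen, twisted between the aryloxy group and a bromine on an electron-poor ring, binds boron poorly. The fallback sets out from 9 and returns at 11, replacing Lewis-acid activation by purely nucleophilic dealkylation. LiI in 2,4,6-collidine at reflux attacks the methyl carbon by SN2, helped by the good leaving ability of the tetrabromoaryloxide. This should give lithium 2,3,4,5-tetrabromo-6-(2-bromophenoxy)phenolate F5, which acidification (1 M HCl) converts into 11.

Further compounds
F1 | step 2 | 1,2,3,4-tetrabromo-5-methoxy-6-(2-nitrophenoxy)benzene | COc1c(Oc2ccccc2[N+](=O)[O-])c(Br)c(Br)c(Br)c1Br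
F2 | step 2 | 2-(2,3,4,5-tetrabromo-6-methoxyphenoxy)aniline | COc1c(Oc2ccccc2N)c(Br)c(Br)c(Br)c1Br
F3 | step 2 | 2-(2,3,4,5-tetrabromo-6-methoxyphenoxy)benzenediazonium bromide | COc1c(Oc2ccccc2[N+]#N)c(Br)c(Br)c(Br)c1Br.[Br-]
F4 | step 1 | 3,4,5,6-tetrabromobenzene-1,2-diol (tetrabromocatechol) | Oc1c(O)c(Br)c(Br)c(Br)c1Br
F5 | step 3 | lithium 2,3,4,5-tetrabromo-6-(2-bromophenoxy)phenolate | [Li+].[O-]c1c(Br)c(Br)c(Br)c(Br)c1Oc1ccccc1Br
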